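In the ash run and the alder run [added ligand] went from 0.44 mM to 1.5 mM. Yet at 40.0 min the right-handed substrate read 31% and 33%, and one reading scatters by 1.5 percentage points.

in all of them: left-handed substrate 0.10 M; right-handed substrate 0.10 M; free catalyst 0.52 mM; stray impurity 0.40 mM

| flask | coupling partner | protic impurity | added ligand | remark | time |
|---|---|---|---|---|---|
| ash | 0.11 M | 5 mM | 0.44 mM | run made earlier |  |
| alder | 0.11 M | 5 mM | 1.5 mM | run made earlier |  |
| north-east | 0.110 M | 5.00 mM | 2.0 mM |  | 50 min |
| south-west | 0.110 M | 5.00 mM | 0.60 mM |  | 50 min |

- ash (time / min: right-handed substrate / %, left-handed substrate / %, left-handed product / %): 4.00: 44, 41, 10; 12.0: 42, 35, 13; 25.0: 37, 31, 18; 40.0: 31, 28, 23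
- alder (time / min: right-handed substrate / %, left-handed substrate / %, left-handed product / %): 3.00: 46, 42, 5; 6.00: 44, 39, 12; 15.0: 41, 36, 17; 40.0: 33, 27, 22

(readings scatter by 1.5 percentage points)

- free catalyst is single-handed; left-handed substrate and right-handed substrate are mirror images of each other, charged as a racemate, each of them at the stated concentration
- the earlier runs were read with a standard deviation of 1.5 percentage points
- steps thought possible: coupling partner + protic impurity -> quenched reagent; coupling partner + free catalyst + left-handed substrate -> free catalyst + left-handed product; free catalyst + stray impurity -> spent catalyst; coupling partner + free catalyst + right-handed substrate -> free catalyst + right-handed product; free catalyst + added ligand <-> idle complex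
- an excess is below zero if the other one leads

- the flask that ends with the higher excess of right-handed substrate over left-handed substrate among what is left of the two, or "neither" when 2 percentage points or less lies between them (north-east / south-west / neither)
- excess of right-handed substrate over left-handed substrate among what is left of the two at the end, north-east
- excess of right-handed substrate over left-handed substrate among what is left of the two at the end, south-west

So we expect north-east and south-west, which differ in [added ligand], to run close together, though north-east's 2.0 mM lies above the 1.5 mM of the alder run. But the question is about an excess, and we can reckon that from the two substrates without fitting a curve. Both handed steps use the same free catalyst and the same coupling partner. If each step is first order in its substrate, those factors cancel between the two hands. We add up the ln of the share left of each substrate over the paired readings of both runs, and divide: s = 1.56, a reading with its scatter. This s is the selectivity factor: ln of the share left of left-handed substrate over ln of the share left of right-handed substrate.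

If f of the right-handed substrate is left, then f^s of the left-handed is left, and the excess is (f − f^s)/(f + f^s). We integrate nothing. At 40.0 min the two runs average f = 64.0%, so the excess is 12.5%. The flasks run to 50 min, not far past that time, so we expect an excess near that in both, with a gap inside 2 points, and we commit to neither.

The forecast, by “Selectivity from ln ratios”, gave 9.5% (5% to 13%) for north-east, 10% (6% to 14%) for south-west, and neither. Its north-east value lies lower than our reckoning.

North-east gives 12.2% and south-west 13.2%, so the answer is neither.

    coupling partner + protic impurity → quenched reagent (k = 200 M⁻¹ min⁻¹)
    coupling partner + free catalyst + left-handed substrate → free catalyst + left-handed product (k = 2000 M⁻² min⁻¹)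
    free catalyst + stray impurity → spent catalyst (k = 1400 M⁻¹ min⁻¹)
    coupling partner + free catalyst + right-handed substrate → free catalyst + right-handed product (k = 1200 M⁻² min⁻¹)
    free catalyst + added ligand ⇌ idle complex (K = 170 M⁻¹, k = 29.0 M⁻¹ min⁻¹)

South-west keeps 67% of its right-handed substrate, and s turns that into an excess of 11.2%. A neighbour of south-west, charged with 0.28 M of coupling partner, keeps 28% of its right-handed substrate at 50 min. The same s gives that neighbour 34.2%, and the neighbour flask stands at 40.0%.

(Readings and results were generated by integration on assumed constants; scatter was added.)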